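**Retrosynthetic overview**

1. Sanggenone H (15) comes from its tris-silyl ether 14 by fluoride deprotection only.
2. Ring C (O1–C2–C3–C4) is cut at C2–C3: 14 comes from diazoketone 13 by Rh(II)-carbenoid insertion into the C2–H bond. This C–H is α to O1 and benzylic to ring B, whose ortho pyran oxygen and para oxygen make it the most hydridic C–H in the precursor. The step closes the pyranone ring and sets C2.
3. 13 comes from methyl ketone 11 by diazo transfer; 11 comes from phenol 10 and benzylic alcohol 8 by Mitsunobu etherification (O1–C2 bond).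
4. The 2,2-dimethyl-2H-pyran ring on ring B comes from aryl 1,1-dimethylpropargyl ether 4 by a [3,3] / [1,5]-H / oxa-6π cascade. C3 of the salicylate is the only free ortho position, which fixes the angular fusion onto the 2-oxygen.
5. Order of ring formation: dimethylpyran ring (step 3), then ring C (step 8).

Key step: step 8

Assumption: the sense of induction of the chiral dirhodium catalyst in step 8 has to be established in the first run. The two enantiomeric tert-leucinate series are equally available.

**Step 1**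
Reactants: 1 methyl 2,4-dihydroxybenzoate
Product: 2 methyl 2-hydroxy-4-[(triisopropylsilyl)oxy]benzoate
Conditions: TIPSCl (1.05 equiv), imidazole (2.2 equiv), DMF, 0 °C to rt
Reagents that add atoms: triisopropylsilyl chloride, CC(C)[Si](Cl)(C(C)C)C(C)C
Why: The 2-OH is hydrogen-bonded to the ester carbonyl and is the poorer nucleophile, so this selective silyl protection should occur at the 4-OH only.

**Step 2**
Reactants: 2 methyl 2-hydroxy-4-[(triisopropylsilyl)oxy]benzoate; 3 3-chloro-3-methylbut-1-yne
Product: 4 methyl 2-[(2-methylbut-3-yn-2-yl)oxy]-4-[(triisopropylsilyl)oxy]benzoate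
Conditions: CuCl2·2H2O (1 mol%), DBU (1.3 equiv), MeCN, 0 °C
Reagents that add atoms: none
Why: Copper-catalysed propargylic substitution of the phenoxide is the mild standard route to hindered aryl 1,1-dimethylpropargyl ethers, and with the 4-oxygen blocked only the 2-oxygen can be alkylated.

**Step 3**
Reactants: 4 methyl 2-[(2-methylbut-3-yn-2-yl)oxy]-4-[(triisopropylsilyl)oxy]benzoate
Product: 7 methyl 2,2-dimethyl-5-[(triisopropylsilyl)oxy]-2H-chromene-8-carboxylate, via ortho-allenylphenol 5 (not isolated), via ortho-quinone methide 6 (not isolated)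
Conditions: o-xylene (0.05 M, degassed), 140 °C, sealed tube
Reagents that add atoms: none
Why: An aromatic propargyl Claisen rearrangement to C3 (the only free position ortho to the 2-oxygen), followed by enolisation, [1,5]-H shift and oxa-6π electrocyclisation, should give the 2H-chromene with the pyran oxygen next to the ester-bearing carbon.

**Step 4**
Reactants: 7 methyl 2,2-dimethyl-5-[(triisopropylsilyl)oxy]-2H-chromene-8-carboxylate
Product: 8 {2,2-dimethyl-5-[(triisopropylsilyl)oxy]-2H-chromen-8-yl}methanol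
Conditions: DIBAL-H (2.5 equiv), CH2Cl2, −78 to 0 °C; aq. Rochelle salt
Reagents that add atoms: none
Why: Hydride reduction of the aryl ester to the benzylic alcohol should leave the aryl silyl ether and the chromene alkene untouched.

**Step 5**
Reactants: 9 2,4,6-trihydroxyacetophenone
Product: 10 1-{2-hydroxy-4,6-bis[(triisopropylsilyl)oxy]phenyl}ethan-1-one
Conditions: TIPSCl (2.1 equiv), imidazole (4.5 equiv), DMF, 0 °C to rt
Reagents that add atoms: triisopropylsilyl chloride, CC(C)[Si](Cl)(C(C)C)C(C)C
Why: Silylation should stop at the bis-ether because the last ortho-OH is locked in a hydrogen bond to the ketone, and the two ortho-OH groups are equivalent so only one bis-ether can form.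

**Step 6**
Reactants: 8 {2,2-dimethyl-5-[(triisopropylsilyl)oxy]-2H-chromen-8-yl}methanol; 10 1-{2-hydroxy-4,6-bis[(triisopropylsilyl)oxy]phenyl}ethan-1-one
Product: 11 1-{2-({2,2-dimethyl-5-[(triisopropylsilyl)oxy]-2H-chromen-8-yl}methoxy)-4,6-bis[(triisopropylsilyl)oxy]phenyl}ethan-1-one
Conditions: PPh3 (1.3 equiv), DIAD (1.3 equiv), THF, 0 °C to rt
Reagents that add atoms: none
Why: Mitsunobu etherification of a primary benzylic alcohol with an acidic ortho-acyl phenol forms the O1–C2 bond under neutral conditions that spare the aryl silyl ethers.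

**Step 7**
Reactants: 11 1-{2-({2,2-dimethyl-5-[(triisopropylsilyl)oxy]-2H-chromen-8-yl}methoxy)-4,6-bis[(triisopropylsilyl)oxy]phenyl}ethan-1-one
Product: 13 2-diazo-1-{2-({2,2-dimethyl-5-[(triisopropylsilyl)oxy]-2H-chromen-8-yl}methoxy)-4,6-bis[(triisopropylsilyl)oxy]phenyl}ethan-1-one, via trifluoroacetyl diketone 12 (not isolated)
Conditions: LiHMDS (1.1 equiv), THF, −78 °C, then CF3CO2CH2CF3 (1.2 equiv); 5% aq. HCl work-up; then MsN3 (1.5 equiv), Et3N (1.5 equiv), H2O (1 equiv), MeCN, rt
Reagents that add atoms: methanesulfonyl azide, CS(=O)(=O)N=[N+]=[N-]; 2,2,2-trifluoroethyl trifluoroacetate, O=C(OCC(F)(F)F)C(F)(F)F (its CF3CO group is carried by 12 only and is lost again)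
Why: In this detrifluoroacetylative diazo transfer the only enolisable position, the methyl ketone, is trifluoroacetylated to activate it, and diazo transfer with loss of the trifluoroacetyl group should give the terminal α-diazoketone.

**Step 8**
Reactants: 13 2-diazo-1-{2-({2,2-dimethyl-5-[(triisopropylsilyl)oxy]-2H-chromen-8-yl}methoxy)-4,6-bis[(triisopropylsilyl)oxy]phenyl}ethan-1-one
Product: 14 (2S)-2-{2,2-dimethyl-5-[(triisopropylsilyl)oxy]-2H-chromen-8-yl}-5,7-bis[(triisopropylsilyl)oxy]-2,3-dihydro-4H-chromen-4-one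
Conditions: Rh2(PTTL)4 [dirhodium tetrakis(N-phthaloyl-tert-leucinate)] (1 mol%, enantiomer chosen to give the (2S)-ketone), toluene, −20 °C to rt, slow addition of 13 at high dilution
Reagents that add atoms: none
Why: Rh(II) expels N2 from 13 to give an electrophilic rhodium carbenoid at the future C3, which inserts into one of the two enantiotopic O–CH2 hydrogens at the future C2 through a hydride-transfer-like three-centre transition state. The closest known reaction type is the dirhodium-catalysed intramolecular C–H insertion of 2-alkoxyaryl α-diazoketones into the O–CH position to give chroman-4-ones, including enantioselective variants with chiral Rh(II) carboxylates. Ring C is closed by a 1,6-insertion that forms the C2–C3 bond through a six-membered cyclic transition state (carbenoid carbon, C4, C4a, C8a, O1, C2); the usual 1,5-position is the oxygen O1, so no five-membered C–H insertion can compete. The C2 stereocentre is set under catalyst control: the chiral carboxylate ligand sphere differentiates the two enantiotopic benzylic hydrogens, and no other stereocentre is present. The step needs chemoselectivity for this C–H insertion over oxonium ylide formation at O1 with 1,2-benzyl shift, over attack on the chromene alkene and over insertion into a protecting group. This should be secured by the high hydridic character of the C2–H bond (α to O1, benzylic to the donor-substituted ring B), the low nucleophilicity of the aryl ether oxygen O1 whose lone pair is delocalised into the acyl-bearing ring, slow addition at high dilution, and silyl ethers that carry no C–H on the atom bound to the 5-oxygen.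

**Step 9**
Reactants: 14 (2S)-2-{2,2-dimethyl-5-[(triisopropylsilyl)oxy]-2H-chromen-8-yl}-5,7-bis[(triisopropylsilyl)oxy]-2,3-dihydro-4H-chromen-4-one
Product: 15 sanggenone H, (2S)-5,7-dihydroxy-2-(5-hydroxy-2,2-dimethyl-2H-chromen-8-yl)-2,3-dihydro-4H-chromen-4-one
Conditions: TBAF (3.3 equiv), AcOH (3.5 equiv), THF, 0 °C
Reagents that add atoms: none
Why: Fluoride-induced cleavage of the three aryl silyl ethers in an acetic acid buffer keeps the liberated phenols protonated, so that base-induced opening of ring C (retro-oxa-Michael) and loss of the C2 configuration should be avoided.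

**Compound list**

1 | methyl 2,4-dihydroxybenzoate | COC(=O)c1ccc(O)cc1O | starting material
2 | methyl 2-hydroxy-4-[(triisopropylsilyl)oxy]benzoate | COC(=O)c1ccc(O[Si](C(C)C)(C(C)C)C(C)C)cc1O | intermediate
3 | 3-chloro-3-methylbut-1-yne | CC(C)(Cl)C#C | starting material
4 | methyl 2-[(2-methylbut-3-yn-2-yl)oxy]-4-[(triisopropylsilyl)oxy]benzoate | COC(=O)c1ccc(O[Si](C(C)C)(C(C)C)C(C)C)cc1OC(C)(C)C#C | intermediate
5 | methyl 2-hydroxy-3-(3-methylbuta-1,2-dien-1-yl)-4-[(triisopropylsilyl)oxy]benzoate (ortho-allenylphenol) | COC(=O)c1ccc(O[Si](C(C)C)(C(C)C)C(C)C)c(C=C=C(C)C)c1O | intermediate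
6 | methyl (5Z)-5-(3-methylbut-2-en-1-ylidene)-6-oxo-4-[(triisopropylsilyl)oxy]cyclohexa-1,3-diene-1-carboxylate (ortho-quinone methide) | CC(C)=C/C=C1\C(=O)C(C(=O)OC)=CC=C1O[Si](C(C)C)(C(C)C)C(C)C | intermediate
7 | methyl 2,2-dimethyl-5-[(triisopropylsilyl)oxy]-2H-chromene-8-carboxylate | COC(=O)c1ccc(O[Si](C(C)C)(C(C)C)C(C)C)c2C=CC(C)(C)Oc12 | intermediate
8 | {2,2-dimethyl-5-[(triisopropylsilyl)oxy]-2H-chromen-8-yl}methanol | OCc1ccc(O[Si](C(C)C)(C(C)C)C(C)C)c2C=CC(C)(C)Oc12 | intermediate
9 | 2,4,6-trihydroxyacetophenone | CC(=O)c1c(O)cc(O)cc1O | starting material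
10 | 1-{2-hydroxy-4,6-bis[(triisopropylsilyl)oxy]phenyl}ethan-1-one | CC(=O)c1c(O)cc(O[Si](C(C)C)(C(C)C)C(C)C)cc1O[Si](C(C)C)(C(C)C)C(C)C | intermediate
11 | 1-{2-({2,2-dimethyl-5-[(triisopropylsilyl)oxy]-2H-chromen-8-yl}methoxy)-4,6-bis[(triisopropylsilyl)oxy]phenyl}ethan-1-one | CC(=O)c1c(OCc2ccc(O[Si](C(C)C)(C(C)C)C(C)C)c3C=CC(C)(C)Oc23)cc(O[Si](C(C)C)(C(C)C)C(C)C)cc1O[Si](C(C)C)(C(C)C)C(C)C | intermediate
12 | 4,4,4-trifluoro-1-{2-({2,2-dimethyl-5-[(triisopropylsilyl)oxy]-2H-chromen-8-yl}methoxy)-4,6-bis[(triisopropylsilyl)oxy]phenyl}butane-1,3-dione | O=C(CC(=O)C(F)(F)F)c1c(OCc2ccc(O[Si](C(C)C)(C(C)C)C(C)C)c3C=CC(C)(C)Oc23)cc(O[Si](C(C)C)(C(C)C)C(C)C)cc1O[Si](C(C)C)(C(C)C)C(C)C | intermediate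
13 | 2-diazo-1-{2-({2,2-dimethyl-5-[(triisopropylsilyl)oxy]-2H-chromen-8-yl}methoxy)-4,6-bis[(triisopropylsilyl)oxy]phenyl}ethan-1-one | [N-]=[N+]=CC(=O)c1c(OCc2ccc(O[Si](C(C)C)(C(C)C)C(C)C)c3C=CC(C)(C)Oc23)cc(O[Si](C(C)C)(C(C)C)C(C)C)cc1O[Si](C(C)C)(C(C)C)C(C)C | intermediate
14 | (2S)-2-{2,2-dimethyl-5-[(triisopropylsilyl)oxy]-2H-chromen-8-yl}-5,7-bis[(triisopropylsilyl)oxy]-2,3-dihydro-4H-chromen-4-one | CC1(C)C=Cc2c(O[Si](C(C)C)(C(C)C)C(C)C)ccc([C@@H]3CC(=O)c4c(O[Si](C(C)C)(C(C)C)C(C)C)cc(O[Si](C(C)C)(C(C)C)C(C)C)cc4O3)c2O1 | intermediate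
15 | sanggenone H, (2S)-5,7-dihydroxy-2-(5-hydroxy-2,2-dimethyl-2H-chromen-8-yl)-2,3-dihydro-4H-chromen-4-one | CC1(C)C=Cc2c(O)ccc([C@@H]3CC(=O)c4c(O)cc(O)cc4O3)c2O1 | target

**Totals**

Total step count: 9. Longest linear sequence: 8 steps (steps 1, 2, 3, 4, 6, 7, 8, 9); step 5 is the one-step side branch.

**Steps most likely to fail and fallbacks**

Step 8. The carbenoid may be intercepted by the lone pair of O1 (oxonium ylide formation followed by a 1,2-shift of the benzylic group). Hydride transfer may also become stepwise, so that the resulting enolate closes through oxygen, or the catalyst may discriminate the two enantiotopic benzylic hydrogens poorly. The fallback sets out from ester 7 and ketone 10 and returns to the route at 14. Crossed Claisen condensation of the dianion of 10 with 7 (LiHMDS, 3.5 equiv, THF, −78 °C to rt) should give the 1,3-diketone F1. Asymmetric transfer hydrogenation (RuCl[(R,R)-TsDPEN](p-cymene), HCO2H/Et3N 5:2, rt) should reduce only the carbonyl next to ring B, since the other is flanked by two ortho substituents, and give the (R)-β-hydroxy ketone F2; the (S,S)-catalyst is used if the usual aryl ketone model does not hold here. Mitsunobu cyclisation (PPh3, DIAD, THF, 0 °C) then closes the O1–C2 bond with inversion to give 14.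

Step 2. O-Alkylation of the hydrogen-bonded, ortho-hindered phenoxide by the tertiary propargylic electrophile may be slow, and base-induced loss of the aryl silyl ether may compete. The fallback sets out from 2 and returns at 7, so that 4 and step 3 are bypassed. Pd-catalysed O-tert-prenylation (Pd(PPh3)4, tert-butyl 2-methylbut-3-en-2-yl carbonate, THF, rt) should give the 1,1-dimethylallyl ether F3. Aromatic Claisen rearrangement (toluene, 110 °C) to the only free ortho position should give the ortho-prenylphenol F4. Oxidative cyclisation with DDQ (toluene, 80 °C) via the ortho-quinone methide should then give chromene 7.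

Step 9. Configurational integrity at C2 may be lost through reversible opening of ring C once phenoxides are present (retro-oxa-Michael, favoured by the para-oxygen of ring B). The fallback sets out from 14 and returns at 15. Desilylation in the presence of an acylating agent (CsF, Ac2O, MeCN, 0 °C) traps each phenoxide as it is released and should give the triacetate F5, which can be recrystallised. The acetates are then removed under near-neutral conditions (NH4OAc, aq. MeOH, rt) to give 15.

**Further compounds**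

F1 | step 8 | 1-{2,2-dimethyl-5-[(triisopropylsilyl)oxy]-2H-chromen-8-yl}-3-{2-hydroxy-4,6-bis[(triisopropylsilyl)oxy]phenyl}propane-1,3-dione | CC1(C)C=Cc2c(O[Si](C(C)C)(C(C)C)C(C)C)ccc(C(=O)CC(=O)c3c(O)cc(O[Si](C(C)C)(C(C)C)C(C)C)cc3O[Si](C(C)C)(C(C)C)C(C)C)c2O1
F2 | step 8 | (3R)-3-{2,2-dimethyl-5-[(triisopropylsilyl)oxy]-2H-chromen-8-yl}-3-hydroxy-1-{2-hydroxy-4,6-bis[(triisopropylsilyl)oxy]phenyl}propan-1-one | CC1(C)C=Cc2c(O[Si](C(C)C)(C(C)C)C(C)C)ccc([C@H](O)CC(=O)c3c(O)cc(O[Si](C(C)C)(C(C)C)C(C)C)cc3O[Si](C(C)C)(C(C)C)C(C)C)c2O1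
F3 | step 2 | methyl 2-[(2-methylbut-3-en-2-yl)oxy]-4-[(triisopropylsilyl)oxy]benzoate | COC(=O)c1ccc(O[Si](C(C)C)(C(C)C)C(C)C)cc1OC(C)(C)C=C
F4 | step 2 | methyl 2-hydroxy-3-(3-methylbut-2-en-1-yl)-4-[(triisopropylsilyl)oxy]benzoate | COC(=O)c1ccc(O[Si](C(C)C)(C(C)C)C(C)C)c(CC=C(C)C)c1O
F5 | step 9 | (2S)-2-[5-(acetyloxy)-2,2-dimethyl-2H-chromen-8-yl]-4-oxo-3,4-dihydro-2H-chromene-5,7-diyl diacetate | CC1(C)C=Cc2c(OC(C)=O)ccc([C@@H]3CC(=O)c4c(OC(C)=O)cc(OC(C)=O)cc4O3)c2O1
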